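Coming from an earlier run, you may want to count one chain per initiator charged, but this flask also holds impurity, at 1.1 mM against 1.00 mM of initiator.

free monomer 0.050 M; initiator 2 mol%; impurity 1.1 mM; time 30 s

    free monomer + living end → monomer in chains + living end, rate k1*[living end]*[free monomer] (k1 = 17 /M/s)
    initiator + impurity → spent initiator (k2 = 10000 /M/s)
    free monomer + initiator → living end + monomer in chains (k3 = 60 /M/s)

- the average divides the monomer in chains by the number of chains begun, living and dead together
- run time (flask): 30 s

- whether the average number of monomer units in a chain (chains begun, living or dead) reaches 20 by 30 s (yes / no)
- average number of monomer units in a chain (chains begun, living or dead) at 30 s

- In the first instants, initiator can meet free monomer, with constant 60 /M/s, or impurity, with constant 10000 /M/s, so you compare those two rates at one moment. With free monomer held at its charge, they are equal when c(impurity) stands at 0.300 mM, and you carry this level through as the break-even impurity.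
- The charge of impurity lies above break-even, so at the start 21.4% of the initiator reacting begins a chain.
- That comparison drifts: as impurity is used, c(impurity) comes closer to break-even. For every small loss of impurity, the chains begun are that loss times break-even over c(impurity), and summing gives break-even times the natural log of the impurity charged over the impurity left.
- The initiator charged must equal the impurity used plus the chains begun. Try chains equal to break-even: that leaves 0.400 mM of impurity, and the sum returns 0.303 mM, which lies close to the trial, so I take that value for the chains begun. At the last moment of this stage, the share of the reacting initiator that begins a chain has climbed to 42.9%.
- In the middle, with the 1.00 mM of initiator used up, no step in the scheme makes or removes a living end. Free monomer therefore falls in a pseudo-first-order way at 0.00516 /s, with a half-life of 134 s, longer than the run.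
- By the end, at 30 s, I reckon that this decay adds 7.17 mM to the chains on top of their first units, which gives an average of 24.6, passing 20 at 23.8 s.
- The forecast says yes with 24.4, against my 24.6, and expects that “It rises steadily and passes 20 at about 24 s”.
- The flask gives yes and an average of 24.4. At 30.0 s, c(living end) stands at 3.01 × 10⁻⁴ M. Initiator is at 0% of its charge and impurity at 36% of its own, which is 0.401 mM, still above break-even. Held against break-even, that level means the last initiator to react split 42.8% toward chains.

All constants belong to no real substance, and the outcome is calculated.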